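## Analysis of the target

The target is a cis-fused decalin. Ring A (C1, C2, C3, C4, C4a, C8a) carries the C1 ketone, a tertiary carbinol at C2, a sec-butyl group at C3 and a quaternary C4 bearing a methyl and a 3-hydroxypropanoyl group. Ring B (C4a, C5, C6, C7, C8, C8a) carries a methyl at C5 and a tertiary carbinol with a hydroxymethyl group at C7. There are eight stereocentres: 2S, 3R, 4R, 4aR, 5R, 7R, 8aS on the bicycle and R in the side chain. Taking the face of H4a and H8a as α, the β face carries the C2 methyl, the C3 sec-butyl, the C4 acyl, the C5 methyl and the C7 hydroxymethyl group; the α face carries C2-OH, the C4 methyl, H5 and C7-OH. The sensitive elements are the β-hydroxy ketone of the side chain (retro-aldol, elimination to a vinyl ketone), the C1/C2 α-ketol (acyloin shift under base) and C8a, which is epimerisable next to the C1 ketone. The difficulty lies in the contiguous array C2–C3–C4–C4a–C5 with a quaternary C4 flanked on both sides, in the exocyclic sec-butyl centre that has no neighbouring handle, and in two tertiary carbinols on different rings. The strategy rests on ring B: H4a is cis to H5 and the C5 methyl is cis to C4. This is the pattern of the endo adduct of an acrylate on a diene made of a vinyl group on C8a and the C8a=C4a double bond, formed through the bonds C4a–C5 and C6–C7, with the ester as the later methyl and the residual C8=C8a alkene as the entry to the C7 oxygen and the cis ring fusion.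

## Retrosynthetic reasoning

**29 ⇐ 28 ⇐ 26.** The last bond cut is the benzyl–oxygen bond of 28, because hydrogenolysis is neutral and the finished molecule tolerates neither base nor strong acid. The terminal C–O bond of the side chain is cut next: the β-hydroxy ketone comes from the vinyl ketone 26 by conjugate borylation and oxidation, so that the labile aldol unit exists only at the very end.

**26 ⇐ 25 ⇐ 24 ⇐ 23.** The acyl chain is cut between the carbonyl carbon and its α carbon: a vinyl nucleophile adds to aldehyde 24, which comes from the nitrile of 23. The nitrile is the form of the acyl carbon throughout because it is the smallest substituent C4 can carry and is inert until needed. Oxidation of 25 raises the side-chain carbinol and C1 together, so the C1 ketone and the epimerisable C8a appear only three steps from the end.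

**23 ⇐ 22 ⇐ 21.** The C7–CH2 bond is cut. A sulfoxonium ylide transfers the methylene to the C7 ketone of 21 in the equatorial sense, and opening of epoxide 22 at its methylene carbon by benzyl alkoxide gives the diol already differentiated. The forward step has to place the oxygen α on a cis-decalin whose ring B chair is fixed by the equatorial C5 methyl.

**21 ⇐ 20 ⇐ 19 ⇐ 18.** H8a and the C7 oxygen are both traced to the C8=C8a alkene of 18: allylic oxidation at the only allylic methylene gives enone 19, and hydrogen is delivered to C8a under direction of the freed α hydroxyl at C1 in 20. Cutting here means the cis fusion is set by a hydroxyl group that the key step already needs as its silyl ether.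

**18 ⇐ 17 ⇐ 16.** The C5 methyl is an ester in disguise: reduction to alcohol 17 and deoxygenation. This is what allows a reactive acrylate, and not an unactivated propene unit, to be the two-carbon partner.

**16 ⇐ 14 + 15.** The bonds C4a–C5 and C6–C7 are cut: ring B is assembled from the semicyclic diene 14 and methyl acrylate 15 in a Lewis-acid-catalysed Diels–Alder reaction. No other cut of ring B creates the C4a/C5 relationship and the C8=C8a alkene in one operation. The forward reaction has to be ortho-selective, endo-selective and selective for the β face of the diene; the first two are inherent, the third must come from ring A.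

**14 ⇐ 13 ⇐ 12 ⇐ 11.** The vinyl–C8a bond is cut to the alkenyl iodide 13 (Stille coupling), the silyl ethers to diol 12, and both C–O bonds at C1 and C2 to the diene 11. A syn-dihydroxylation anti to the sec-butyl group gives the α,α-diol in one step. The alternative, reduction of a C1 ketone next to the C2 carbinol, would depend on which of two closely balanced chair conformers reacts and was therefore not used.

**11 ⇐ 10 ⇐ 9 ⇐ 8.** The C1=C2 double bond comes from the C1 ketone by reduction and syn-dehydration (10), and the iodine from α-iodination of enone 8 (9). The enone thus supplies both the handle at C8a and the alkene for the diol.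

**8 ⇐ 6 ⇐ 5 ⇐ 4.** The sec-butyl centre is cut at its C–H bond: catalyst-controlled hydrogenation of the (E)-butenyl group of 5. The ring alkene is saturated at the same time and restored regiospecifically from 6 by a Saegusa–Ito oxidation. The C2 methyl is put in at the enone stage 4, where C2 is the only enolisable carbon.

**4 ⇐ 2 + 3; 2 ⇐ 1.** The C3–C1′ bond is cut: rhodium-catalysed conjugate addition of boronic acid 3 desymmetrises the prochiral dienone 2 and fixes C3 and C4 together. The dienone 2 comes from the saturated ketone 1 by dehydrogenation.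

## Alternatives that were turned down

**Alternative 1:** The cuts are C2–C3 and the C4–methyl bond on an unsaturated δ-lactone A2, whose α carbon (the future C4) carries a 4-methoxy-2-methylphenyl ring as ring B in aromatic form and whose ethyl-bearing carbon is the future sec-butyl centre. In the forward key step an acetate ester enolate adds to C3 of A2 and the lactone enolate is trapped by a methyl electrophile, giving A1; two C–C bonds, C3 and the benzylic quaternary C4 are made in one flask, and no ring closes.
- For: the ring controls both additions (nucleophile anti to the ethyl group, methyl anti to the new C3 substituent). The sec-butyl centre arrives in a building block and needs no catalyst-controlled hydrogenation; on that point it is stronger than the chosen route, which spends steps 2 and 4 on catalyst control. The C4 acyl carbon is present as the lactone carbonyl.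
- Against: ring B is still a benzene ring. C4a, C5 and C8a would have to be created from a flat arene next to a benzylic quaternary carbon, with nothing to control three centres. Ring A must still be closed at C1–C8a, C2 still needs its methyl and hydroxyl, and the lactone oxygen must be removed to free the sec-butyl methyl.
- Comparison: the chosen cycloaddition sets C4a and C5 with the relative configuration given by the endo rule. In place of the built-in sec-butyl centre it offers a ring A whose centres are all settled before the key step.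

**Alternative 2:** The cuts are C4–C4a and C4′–C7, where C4′ is a nitro-bearing carbon that later becomes the acyl carbon. In A4 a ring B silyl dienol ether (C7, C6, C5, C4a) is tethered through C8a–C1–C2–C3 to a trisubstituted nitroalkene; the intramolecular Diels–Alder reaction closes ring A and a bicyclo[2.2.2]octene bridge to give the cage A3, which is then opened by a retro-Henry fragmentation to the C7 ketone and a nitromethyl group on C4.
- For: it is intramolecular and sets the quaternary C4 and C4a in one step. It brings in the C7 oxygen and the acyl carbon without an allylic oxidation, which is a real saving over the chosen route after the cycloaddition.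
- Against: A4 needs C2, C3 and the sec-butyl centre built on an open chain, and carries a labile C8a centre between the C1 ketone and the dienol ether. The orientation of the nitroalkene in the cage decides which C4 substituent is β and is controlled by the tether alone. C5 is left as an alkene carbon, so its methyl centre needs a later reduction of uncertain facial sense. A Nef reaction and chain extension follow.
- Comparison: both routes carry a facial question in the key step, but the chosen one sets C5 in that step and keeps C4 as a pre-formed centre.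

**Alternative 3:** The cut is C3–C4. The silyl ketene acetal of the cis-fused δ-lactone A6 (carbonyl C4′, ring oxygen on C1, an (E)-alkenyl chain C2=C3 carrying the sec-butyl group on C1) undergoes an Ireland–Claisen rearrangement that bonds C4 to C3, closes ring A and gives acid A5 with a C1=C2 double bond.
- For: the rearrangement is stereospecific. The C1 carbinol configuration and the alkene geometry are transferred to C3 and C4 through a tied transition state, which is stronger than relying on a facial preference. The acid is a direct handle for the acyl chain, and the C1=C2 alkene is the right substrate for the α-face dihydroxylation.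
- Against: the six-membered lactone forces a boat transition state of bicyclo[2.2.2]octane type that joins a fully substituted ketene acetal carbon to the sec-butyl-bearing terminus. Ionisation of the allylic C1–O bond and elimination compete. A6 needs a stereodefined trisubstituted alkene, an enantiopure carbinol, and C4a, C5 and C8a set beforehand on ring B, so the number of stereocontrolled operations is not smaller.
- Comparison: it makes one bond where the chosen key step makes two bonds, one ring and two centres.

Key step: step 12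

**Convention.** Target numbering is used for every compound. With ring A drawn so that C1→C2→C3→C4→C4a→C8a runs clockwise, α substituents point toward the viewer (the face of H4a and H8a in the target) and β substituents away.

**Assumption.** Compounds 1, 3 and 15 are taken as purchasable building blocks.

## Route

Step 1
Reactants: 1 1-methyl-4-oxocyclohexane-1-carbonitrile
Product: 2 1-methyl-4-oxocyclohexa-2,5-diene-1-carbonitrile
Conditions: IBX (3 equiv), DMSO/fluorobenzene, 80 °C
Reagents that add atoms: none
Why: Twofold α,β-dehydrogenation of a ketone by 2-iodoxybenzoic acid; the 4,4-disubstitution stops the oxidation at the cross-conjugated dienone, which cannot tautomerise to a phenol, and no stereocentre is present.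

Step 2
Reactants: 2 1-methyl-4-oxocyclohexa-2,5-diene-1-carbonitrile; 3 (Z)-but-2-en-2-ylboronic acid
Product: 4 6-[(2E)-but-2-en-2-yl]-1-methyl-4-oxocyclohex-2-ene-1-carbonitrile (butenyl 3β, methyl 4α, nitrile 4β; butenyl cis to nitrile)
Conditions: 3 (1.5 equiv), [Rh(OH)((R)-binap)]2 (3 mol %), dioxane/H2O 10:1, 40 °C
Reagents that add atoms: none
Why: Hayashi–Miyaura rhodium-catalysed asymmetric 1,4-addition (transmetalation with retention of alkene geometry, insertion of the enone, protonolysis); the ligand selects one enone enantioface, which on the prochiral dienone means one of the two enantiotopic double bonds, and the alkenyl group enters syn to the small nitrile and anti to the C4 methyl, so C3 and C4 are set together; the (R) ligand is the one that gives the corresponding sense with cyclohex-2-enone.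

Step 3
Reactants: 4 6-[(2E)-but-2-en-2-yl]-1-methyl-4-oxocyclohex-2-ene-1-carbonitrile
Product: 5 6-[(2E)-but-2-en-2-yl]-1,5-dimethyl-4-oxocyclohex-2-ene-1-carbonitrile (methyl 2α, trans to the 3β-butenyl group; 4α-methyl, 4β-nitrile)
Conditions: i-Pr2NLi, THF, −78 °C; MeI, −78 → −20 °C
Reagents that add atoms: iodomethane CI
Why: Kinetic enolate alkylation; C2 is the only enolisable carbon (C8a is vinylic, the γ carbon C4 is quaternary) and iodomethane approaches anti to the C3 substituent; the C2 configuration is temporary because C2 becomes trigonal in step 8.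

Step 4
Reactants: 5 6-[(2E)-but-2-en-2-yl]-1,5-dimethyl-4-oxocyclohex-2-ene-1-carbonitrile
Product: 6 2-[(2R)-butan-2-yl]-1,3-dimethyl-4-oxocyclohexane-1-carbonitrile (2α-methyl, 3β-sec-butyl, 4α-methyl, 4β-nitrile)
Conditions: H2 (50 bar), [Ir(cod)(L*)][B(3,5-(CF3)2C6H3)4] (1–2 mol %; L* = 2-phenyl-6,7-dihydro-5H-cyclopenta[b]pyridin-7-yl di-tert-butylphosphinite, enantiomer matched to the (R) centre), CH2Cl2, rt
Reagents that add atoms: none
Why: Iridium-catalysed asymmetric hydrogenation of an unfunctionalised (E)-trisubstituted alkene, the class to which (E)-2-cyclohexylbut-2-ene belongs; the catalyst should deliver hydrogen to one face of the butenyl group and set the (R) sec-butyl centre, the ring double bond is saturated in the same operation and is restored in step 5, and ketone and nitrile are not reduced.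

Step 5
Reactants: 6 2-[(2R)-butan-2-yl]-1,3-dimethyl-4-oxocyclohexane-1-carbonitrile
Product: 8 6-[(2R)-butan-2-yl]-1,5-dimethyl-4-oxocyclohex-2-ene-1-carbonitrile (2α-methyl, 3β-sec-butyl, 4α-methyl, 4β-nitrile), via trimethylsilyl enol ether 7 (not isolated)
Conditions: i-Pr2NLi, Me3SiCl, THF, −78 °C; then Pd(OAc)2 (1.1 equiv), MeCN, rt
Reagents that add atoms: chlorotrimethylsilane C[Si](C)(C)Cl (silicon only in 7)
Why: Saegusa–Ito oxidation; the kinetic enolate forms at the C8a methylene and not at the tertiary, methyl-bearing C2, so the double bond returns only as C4a=C8a and no stereocentre is touched.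

Step 6
Reactants: 8 6-[(2R)-butan-2-yl]-1,5-dimethyl-4-oxocyclohex-2-ene-1-carbonitrile
Product: 9 6-[(2R)-butan-2-yl]-3-iodo-1,5-dimethyl-4-oxocyclohex-2-ene-1-carbonitrile (iodine on C8a)
Conditions: I2, pyridine/CH2Cl2 1:1, rt
Reagents that add atoms: iodine II
Why: α-Iodination of an enone by amine conjugate addition, iodination of the enolate and elimination, a reaction known for 4,4-disubstituted cyclohexenones; it installs the coupling handle at C8a.

Step 7
Reactants: 9 6-[(2R)-butan-2-yl]-3-iodo-1,5-dimethyl-4-oxocyclohex-2-ene-1-carbonitrile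
Product: 10 6-[(2R)-butan-2-yl]-4-hydroxy-3-iodo-1,5-dimethylcyclohex-2-ene-1-carbonitrile (hydroxyl 1β, cis to H2)
Conditions: NaBH4, CeCl3·7H2O, MeOH, −40 °C
Reagents that add atoms: none
Why: Luche 1,2-reduction; in the conformer with the C2 methyl, the sec-butyl group and the C4 methyl all equatorial, axial hydride delivery from the α face should give the 1β alcohol, cis to H2; this carbinol centre is removed in step 8.

Step 8
Reactants: 10 6-[(2R)-butan-2-yl]-4-hydroxy-3-iodo-1,5-dimethylcyclohex-2-ene-1-carbonitrile
Product: 11 6-[(2R)-butan-2-yl]-3-iodo-1,5-dimethylcyclohexa-2,4-diene-1-carbonitrile (3β-sec-butyl, 4α-methyl, 4β-nitrile)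
Conditions: methyl N-(triethylammoniosulfonyl)carbamate (Burgess reagent), toluene, 70 °C
Reagents that add atoms: none
Why: Syn dehydration through the sulfamate ester; H2 is the only β hydrogen (C8a carries none) and is cis to the C1 oxygen, so the C1=C2 bond forms in conjugation with the iodoalkene.

Step 9
Reactants: 11 6-[(2R)-butan-2-yl]-3-iodo-1,5-dimethylcyclohexa-2,4-diene-1-carbonitrile
Product: 12 6-[(2R)-butan-2-yl]-4,5-dihydroxy-3-iodo-1,5-dimethylcyclohex-2-ene-1-carbonitrile (1α-OH, 2α-OH, 2β-methyl, 3β-sec-butyl, 4α-methyl, 4β-nitrile)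
Conditions: OsO4 (5 mol %), N-methylmorpholine N-oxide, acetone/H2O, 0 °C → rt
Reagents that add atoms: osmium tetroxide O=[Os](=O)(=O)=O; N-methylmorpholine N-oxide C[N+]1([O-])CCOCC1
Why: Catalytic syn-dihydroxylation (Upjohn conditions); the reagent takes the electron-rich trisubstituted C1=C2 bond and leaves the iodine-deactivated C4a=C8a bond next to the quaternary carbon, and it adds anti to the allylic sec-butyl group on C3, which sets C1 and C2 together as the α,α-diol.

Step 10
Reactants: 12 6-[(2R)-butan-2-yl]-4,5-dihydroxy-3-iodo-1,5-dimethylcyclohex-2-ene-1-carbonitrile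
Product: 13 6-[(2R)-butan-2-yl]-3-iodo-1,5-dimethyl-4,5-bis(triethylsilyloxy)cyclohex-2-ene-1-carbonitrile (1α- and 2α-silyloxy)
Conditions: Et3SiOTf (3 equiv), 2,6-lutidine, CH2Cl2, −78 → 0 °C
Reagents that add atoms: triethylsilyl trifluoromethanesulfonate CC[Si](CC)(CC)OS(=O)(=O)C(F)(F)F
Why: Silylation with a silyl triflate, reactive enough for the tertiary C2 hydroxyl; one group on both oxygens means one step on and one step off, and the C1 silyl ether is the α-face shield of the key step.

Step 11
Reactants: 13 6-[(2R)-butan-2-yl]-3-iodo-1,5-dimethyl-4,5-bis(triethylsilyloxy)cyclohex-2-ene-1-carbonitrile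
Product: 14 6-[(2R)-butan-2-yl]-3-ethenyl-1,5-dimethyl-4,5-bis(triethylsilyloxy)cyclohex-2-ene-1-carbonitrile (vinyl on C8a; 1α- and 2α-silyloxy, 2β-methyl, 3β-sec-butyl, 4α-methyl, 4β-nitrile)
Conditions: Bu3SnCH=CH2, Pd(PPh3)4 (5 mol %), CuI (10 mol %), DMF, 50 °C
Reagents that add atoms: tributyl(vinyl)stannane C=C[Sn](CCCC)(CCCC)CCCC
Why: Stille coupling of an alkenyl iodide with retention of the ring double bond, with copper co-catalysis for the hindered C8a position; it gives the semicyclic diene, which is used without storage.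

Step 12
Reactants: 14 6-[(2R)-butan-2-yl]-3-ethenyl-1,5-dimethyl-4,5-bis(triethylsilyloxy)cyclohex-2-ene-1-carbonitrile; 15 methyl prop-2-enoate
Product: 16 methyl 3β-[(2R)-butan-2-yl]-4β-cyano-2β,4α-dimethyl-1α,2α-bis(triethylsilyloxy)-1,2,3,4,4a,5,6,7-octahydronaphthalene-5β-carboxylate (H4a α; C8=C8a alkene)
Conditions: 15 (5 equiv), Et2AlCl (2.2 equiv), CH2Cl2, −78 → −30 °C
Reagents that add atoms: none
Why: Et2AlCl binds the acrylate carbonyl and the s-cis diene C7=C8–C8a=C4a adds it in a concerted but asynchronous [4+2] cycloaddition, the known Lewis-acid-catalysed Diels–Alder reaction of 1-vinylcyclohexenes with acrylates. Bonding of the acrylate β carbon (C6) to the unhindered vinyl terminus C7 runs ahead and leaves positive charge on the more substituted C8–C8a–C4a unit, which is why the ester-bearing carbon C5 ends on C4a (ortho adduct) although C4a is neopentyl. Ring B is closed by this intermolecular cycloaddition, suprafacial on both partners, with the new double bond at C8=C8a. For C4a the acrylate has to come from the β face: in the half-chair with the sec-butyl group equatorial the C1 silyl ether is pseudo-axial on the α face, where it also avoids A(1,2) strain with the vinyl group, and it covers C8a and C8 where the endo ester must sit, whereas the β face next to C4a carries only the rod-like nitrile, the C4 methyl being α. For C5 the endo transition state, reinforced by the Lewis acid, puts the ester cis to C4, the outside substituent of the diene terminus, which is 5β with H5 cis to H4a. The step therefore needs ortho, endo and diene-face selectivity; the first two are inherent to the catalysed reaction, the third rests on the C1 silyl ether and the small nitrile and is the main risk. The silyl ethers, the nitrile (which takes up one equivalent of Lewis acid) and the sec-butyl centre are spectators.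

Step 13
Reactants: 16 methyl 3β-[(2R)-butan-2-yl]-4β-cyano-2β,4α-dimethyl-1α,2α-bis(triethylsilyloxy)-1,2,3,4,4a,5,6,7-octahydronaphthalene-5β-carboxylate
Product: 17 3β-[(2R)-butan-2-yl]-5β-(hydroxymethyl)-2β,4α-dimethyl-1α,2α-bis(triethylsilyloxy)-1,2,3,4,4a,5,6,7-octahydronaphthalene-4β-carbonitrile (H4a α)
Conditions: LiBH4, THF, 0 °C → rt
Reagents that add atoms: none
Why: Borohydride reduction of an ester to the primary alcohol; LiBH4 leaves the tertiary nitrile, the alkene and the silyl ethers, and the absence of alkoxide base keeps C5 from epimerising before it is reduced.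

Step 14
Reactants: 17 3β-[(2R)-butan-2-yl]-5β-(hydroxymethyl)-2β,4α-dimethyl-1α,2α-bis(triethylsilyloxy)-1,2,3,4,4a,5,6,7-octahydronaphthalene-4β-carbonitrile
Product: 18 3β-[(2R)-butan-2-yl]-2β,4α,5β-trimethyl-1α,2α-bis(triethylsilyloxy)-1,2,3,4,4a,5,6,7-octahydronaphthalene-4β-carbonitrile (H4a α)
Conditions: 2-nitrobenzenesulfonylhydrazide, PPh3, diethyl azodicarboxylate, THF, −30 °C → rt
Reagents that add atoms: none
Why: Mitsunobu displacement of the primary alcohol by the sulfonylhydrazide, then loss of sulfinic acid and of N2 from the monoalkyl diazene, a one-flask reductive deoxygenation of primary alcohols; no stereocentre changes and the C5 methyl keeps the β configuration set in step 12.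

Step 15
Reactants: 18 3β-[(2R)-butan-2-yl]-2β,4α,5β-trimethyl-1α,2α-bis(triethylsilyloxy)-1,2,3,4,4a,5,6,7-octahydronaphthalene-4β-carbonitrile
Product: 19 3β-[(2R)-butan-2-yl]-2β,4α,5β-trimethyl-7-oxo-1α,2α-bis(triethylsilyloxy)-1,2,3,4,4a,5,6,7-octahydronaphthalene-4β-carbonitrile (H4a α; C8=C8a enone)
Conditions: CrO3, 3,5-dimethylpyrazole, CH2Cl2, −20 °C
Reagents that add atoms: chromium trioxide O=[Cr](=O)=O
Why: Allylic oxidation of a trisubstituted cycloalkene to the enone; C7 is the only allylic methylene (C1 and C4a are hindered methines, C1 bearing the silyl ether), so the C7 ketone conjugated with C8=C8a should form.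

Step 16
Reactants: 19 3β-[(2R)-butan-2-yl]-2β,4α,5β-trimethyl-7-oxo-1α,2α-bis(triethylsilyloxy)-1,2,3,4,4a,5,6,7-octahydronaphthalene-4β-carbonitrile
Product: 20 3β-[(2R)-butan-2-yl]-1α,2α-dihydroxy-2β,4α,5β-trimethyl-7-oxo-1,2,3,4,4a,5,6,7-octahydronaphthalene-4β-carbonitrile (H4a α)
Conditions: HF·pyridine, THF, 0 °C → rt
Reagents that add atoms: none
Why: Fluoride cleavage of both triethylsilyl ethers under mildly acidic conditions that do not deconjugate the enone; it frees the C1 hydroxyl as directing group.

Step 17
Reactants: 20 3β-[(2R)-butan-2-yl]-1α,2α-dihydroxy-2β,4α,5β-trimethyl-7-oxo-1,2,3,4,4a,5,6,7-octahydronaphthalene-4β-carbonitrile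
Product: 21 3β-[(2R)-butan-2-yl]-1α,2α-dihydroxy-2β,4α,5β-trimethyl-7-oxodecahydronaphthalene-4β-carbonitrile (H4a α, H8a α; cis-fused)
Conditions: H2 (1–4 atm), [Ir(cod)(PCy3)(py)]PF6 (10 mol %), CH2Cl2, rt
Reagents that add atoms: none
Why: Hydroxyl-directed homogeneous hydrogenation; the allylic α hydroxyl at C1 binds the iridium centre and hydrogen is delivered to the α face of C8=C8a, the face that is also free of the syn-axial C2 methyl and C4 nitrile, which should give H8a α and the cis ring fusion.

Step 18
Reactants: 21 3β-[(2R)-butan-2-yl]-1α,2α-dihydroxy-2β,4α,5β-trimethyl-7-oxodecahydronaphthalene-4β-carbonitrile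
Product: 22 spiro-epoxide of 21 at C7: 3β-[(2R)-butan-2-yl]-1α,2α-dihydroxy-2β,4α,5β-trimethyloctahydrospiro[naphthalene-7,2′-oxirane]-4β-carbonitrile (epoxide oxygen α, methylene β; H4a α, H8a α)
Conditions: Me3S(O)I, NaH, DMSO, rt
Reagents that add atoms: trimethylsulfoxonium iodide C[S+](C)(C)=O.[I-]
Why: Corey–Chaykovsky epoxidation with the sulfoxonium ylide, whose reversible addition leads to the equatorial C–CH2 bond; in the ring B chair that keeps the C5 methyl equatorial the axial position at C7 is α, so the oxygen should end α and the methylene β.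

Step 19
Reactants: 22 spiro-epoxide (epoxide oxygen α at C7)
Product: 23 7β-[(benzyloxy)methyl]-3β-[(2R)-butan-2-yl]-1α,2α,7α-trihydroxy-2β,4α,5β-trimethyldecahydronaphthalene-4β-carbonitrile (H4a α, H8a α)
Conditions: NaH, BnOH, 90 °C
Reagents that add atoms: benzyl alcohol OCc1ccccc1
Why: Base-mediated SN2 opening of the 2,2-disubstituted epoxide at its methylene carbon; the C7–O bond is not touched, so C7 keeps its configuration, and the primary hydroxyl arrives already protected as the benzyl ether.

Step 20
Reactants: 23 7β-[(benzyloxy)methyl]-3β-[(2R)-butan-2-yl]-1α,2α,7α-trihydroxy-2β,4α,5β-trimethyldecahydronaphthalene-4β-carbonitrile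
Product: 24 7β-[(benzyloxy)methyl]-3β-[(2R)-butan-2-yl]-1α,2α,7α-trihydroxy-2β,4α,5β-trimethyldecahydronaphthalene-4β-carbaldehyde (H4a α, H8a α)
Conditions: i-Bu2AlH (6 equiv), toluene, −78 → 0 °C; aqueous tartaric acid
Reagents that add atoms: water O
Why: Partial reduction of a nitrile to the N-aluminio imine and hydrolysis to the aldehyde, reliable for hindered tertiary nitriles; the three hydroxyls travel as aluminium alkoxides and the aldehyde has no α hydrogen.

Step 21
Reactants: 24 7β-[(benzyloxy)methyl]-3β-[(2R)-butan-2-yl]-1α,2α,7α-trihydroxy-2β,4α,5β-trimethyldecahydronaphthalene-4β-carbaldehyde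
Product: 25 7β-[(benzyloxy)methyl]-3β-[(2R)-butan-2-yl]-4β-(1-hydroxyprop-2-en-1-yl)-2β,4α,5β-trimethyldecahydronaphthalene-1α,2α,7α-triol (both carbinol epimers; H4a α, H8a α)
Conditions: CH2=CHMgBr (6 equiv), THF, 0 °C
Reagents that add atoms: vinylmagnesium bromide C=C[Mg]Br
Why: Grignard 1,2-addition to a non-enolisable aldehyde; the new carbinol centre is of no consequence because it is oxidised in step 22.

Step 22
Reactants: 25 7β-[(benzyloxy)methyl]-3β-[(2R)-butan-2-yl]-4β-(1-hydroxyprop-2-en-1-yl)-2β,4α,5β-trimethyldecahydronaphthalene-1α,2α,7α-triol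
Product: 26 7β-[(benzyloxy)methyl]-3β-[(2R)-butan-2-yl]-2α,7α-dihydroxy-2β,4α,5β-trimethyl-4β-(prop-2-enoyl)octahydronaphthalen-1(2H)-one (H4a α, H8a α)
Conditions: IBX (4 equiv), DMSO, rt → 40 °C
Reagents that add atoms: none
Why: 2-Iodoxybenzoic acid oxidises both secondary alcohols (C1 and the allylic side-chain carbinol) and, unlike periodinane or periodate oxidants, does not cleave the C1–C2 glycol; tertiary alcohols and the benzyl ether are inert, and the neutral medium leaves the now epimerisable C8a alone.

Step 23
Reactants: 26 7β-[(benzyloxy)methyl]-3β-[(2R)-butan-2-yl]-2α,7α-dihydroxy-2β,4α,5β-trimethyl-4β-(prop-2-enoyl)octahydronaphthalen-1(2H)-one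
Product: 28 7β-[(benzyloxy)methyl]-3β-[(2R)-butan-2-yl]-2α,7α-dihydroxy-4β-(3-hydroxypropanoyl)-2β,4α,5β-trimethyloctahydronaphthalen-1(2H)-one (H4a α, H8a α), via β-boryl ketone 27 (not isolated)
Conditions: B2pin2 (1.1 equiv), CuCl (5 mol %), NaOt-Bu (5 mol %), bis[2-(diphenylphosphino)phenyl] ether (5 mol %), MeOH (2 equiv), THF, rt; then H2O2, aqueous NaHCO3, 0 °C
Reagents that add atoms: bis(pinacolato)diboron CC1(C)OB(OC1(C)C)B1OC(C)(C)C(C)(C)O1 (boron only in 27); hydrogen peroxide OO
Why: Copper-catalysed conjugate borylation of the vinyl ketone, the only Michael acceptor present, and oxidation of the C–B bond give the β-hydroxy ketone under nearly neutral conditions that avoid retro-aldol and elimination; the hindered C1 ketone is not attacked.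

Step 24
Reactants: 28 7β-[(benzyloxy)methyl]-3β-[(2R)-butan-2-yl]-2α,7α-dihydroxy-4β-(3-hydroxypropanoyl)-2β,4α,5β-trimethyloctahydronaphthalen-1(2H)-one
Product: 29 (2S,3R,4R,4aR,5R,7R,8aS)-3-[(2R)-butan-2-yl]-2,7-dihydroxy-7-(hydroxymethyl)-4-(3-hydroxypropanoyl)-2,4,5-trimethyloctahydronaphthalen-1(2H)-one (target)
Conditions: H2 (1 atm), Pd/C, EtOAc, rt
Reagents that add atoms: none
Why: Hydrogenolysis of the benzyl ether under neutral conditions, placed last because the β-hydroxy ketone, the α-ketol and C8a of the target tolerate neither base nor strong acid; ketones and tertiary alcohols are untouched.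

## Compound list

1 | 1-methyl-4-oxocyclohexane-1-carbonitrile | CC1(C#N)CCC(=O)CC1 | starting material
2 | 1-methyl-4-oxocyclohexa-2,5-diene-1-carbonitrile | CC1(C#N)C=CC(=O)C=C1 | intermediate
3 | (Z)-but-2-en-2-ylboronic acid | C/C=C(\C)B(O)O | starting material
4 | 6-[(2E)-but-2-en-2-yl]-1-methyl-4-oxocyclohex-2-ene-1-carbonitrile (3β-butenyl, 4α-methyl, 4β-nitrile) | C/C=C(\C)[C@@H]1[C@](C)(C#N)C=CC(=O)C1 | intermediate
5 | 6-[(2E)-but-2-en-2-yl]-1,5-dimethyl-4-oxocyclohex-2-ene-1-carbonitrile (2α-methyl, 3β-butenyl, 4α-methyl, 4β-nitrile) | C/C=C(\C)[C@@H]1[C@](C)(C#N)C=CC(=O)[C@H]1C | intermediate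
6 | 2-[(2R)-butan-2-yl]-1,3-dimethyl-4-oxocyclohexane-1-carbonitrile (2α-methyl, 3β-sec-butyl, 4α-methyl, 4β-nitrile) | CC[C@@H](C)[C@@H]1[C@](C)(C#N)CCC(=O)[C@H]1C | intermediate
7 | 2-[(2R)-butan-2-yl]-1,3-dimethyl-4-(trimethylsilyloxy)cyclohex-4-ene-1-carbonitrile (C1=C8a silyl enol ether) | CC[C@@H](C)[C@@H]1[C@](C)(C#N)CC=C(O[Si](C)(C)C)[C@H]1C | intermediate
8 | 6-[(2R)-butan-2-yl]-1,5-dimethyl-4-oxocyclohex-2-ene-1-carbonitrile (2α-methyl, 3β-sec-butyl, 4α-methyl, 4β-nitrile) | CC[C@@H](C)[C@@H]1[C@](C)(C#N)C=CC(=O)[C@H]1C | intermediate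
9 | 6-[(2R)-butan-2-yl]-3-iodo-1,5-dimethyl-4-oxocyclohex-2-ene-1-carbonitrile | CC[C@@H](C)[C@@H]1[C@](C)(C#N)C=C(I)C(=O)[C@H]1C | intermediate
10 | 6-[(2R)-butan-2-yl]-4-hydroxy-3-iodo-1,5-dimethylcyclohex-2-ene-1-carbonitrile (1β-hydroxy, cis to H2) | CC[C@@H](C)[C@@H]1[C@](C)(C#N)C=C(I)[C@H](O)[C@H]1C | intermediate
11 | 6-[(2R)-butan-2-yl]-3-iodo-1,5-dimethylcyclohexa-2,4-diene-1-carbonitrile | CC[C@@H](C)[C@@H]1[C@](C)(C#N)C=C(I)C=C1C | intermediate
12 | 6-[(2R)-butan-2-yl]-4,5-dihydroxy-3-iodo-1,5-dimethylcyclohex-2-ene-1-carbonitrile (1α,2α-diol, 2β-methyl) | CC[C@@H](C)[C@@H]1[C@](C)(C#N)C=C(I)[C@@H](O)[C@@]1(C)O | intermediate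
13 | 6-[(2R)-butan-2-yl]-3-iodo-1,5-dimethyl-4,5-bis(triethylsilyloxy)cyclohex-2-ene-1-carbonitrile | CC[C@@H](C)[C@@H]1[C@](C)(C#N)C=C(I)[C@@H](O[Si](CC)(CC)CC)[C@@]1(C)O[Si](CC)(CC)CC | intermediate
14 | 6-[(2R)-butan-2-yl]-3-ethenyl-1,5-dimethyl-4,5-bis(triethylsilyloxy)cyclohex-2-ene-1-carbonitrile (ring A diene) | CC[C@@H](C)[C@@H]1[C@](C)(C#N)C=C(C=C)[C@@H](O[Si](CC)(CC)CC)[C@@]1(C)O[Si](CC)(CC)CC | intermediate
15 | methyl prop-2-enoate | C=CC(=O)OC | starting material
16 | methyl 3β-[(2R)-butan-2-yl]-4β-cyano-2β,4α-dimethyl-1α,2α-bis(triethylsilyloxy)-1,2,3,4,4a,5,6,7-octahydronaphthalene-5β-carboxylate (H4a α) | CC[C@@H](C)[C@@H]1[C@](C)(C#N)[C@@H]2[C@H](C(=O)OC)CCC=C2[C@@H](O[Si](CC)(CC)CC)[C@@]1(C)O[Si](CC)(CC)CC | intermediate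
17 | 3β-[(2R)-butan-2-yl]-5β-(hydroxymethyl)-2β,4α-dimethyl-1α,2α-bis(triethylsilyloxy)-1,2,3,4,4a,5,6,7-octahydronaphthalene-4β-carbonitrile | CC[C@@H](C)[C@@H]1[C@](C)(C#N)[C@@H]2[C@H](CO)CCC=C2[C@@H](O[Si](CC)(CC)CC)[C@@]1(C)O[Si](CC)(CC)CC | intermediate
18 | 3β-[(2R)-butan-2-yl]-2β,4α,5β-trimethyl-1α,2α-bis(triethylsilyloxy)-1,2,3,4,4a,5,6,7-octahydronaphthalene-4β-carbonitrile | CC[C@@H](C)[C@@H]1[C@](C)(C#N)[C@@H]2[C@H](C)CCC=C2[C@@H](O[Si](CC)(CC)CC)[C@@]1(C)O[Si](CC)(CC)CC | intermediate
19 | 3β-[(2R)-butan-2-yl]-2β,4α,5β-trimethyl-7-oxo-1α,2α-bis(triethylsilyloxy)-1,2,3,4,4a,5,6,7-octahydronaphthalene-4β-carbonitrile | CC[C@@H](C)[C@@H]1[C@](C)(C#N)[C@@H]2[C@H](C)CC(=O)C=C2[C@@H](O[Si](CC)(CC)CC)[C@@]1(C)O[Si](CC)(CC)CC | intermediate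
20 | 3β-[(2R)-butan-2-yl]-1α,2α-dihydroxy-2β,4α,5β-trimethyl-7-oxo-1,2,3,4,4a,5,6,7-octahydronaphthalene-4β-carbonitrile | CC[C@@H](C)[C@@H]1[C@](C)(C#N)[C@@H]2[C@H](C)CC(=O)C=C2[C@@H](O)[C@@]1(C)O | intermediate
21 | 3β-[(2R)-butan-2-yl]-1α,2α-dihydroxy-2β,4α,5β-trimethyl-7-oxodecahydronaphthalene-4β-carbonitrile (H4a α, H8a α) | CC[C@@H](C)[C@@H]1[C@](C)(C#N)[C@@H]2[C@H](C)CC(=O)C[C@@H]2[C@@H](O)[C@@]1(C)O | intermediate
22 | 3β-[(2R)-butan-2-yl]-1α,2α-dihydroxy-2β,4α,5β-trimethyloctahydrospiro[naphthalene-7,2′-oxirane]-4β-carbonitrile (epoxide oxygen α) | CC[C@@H](C)[C@@H]1[C@](C)(C#N)[C@@H]2[C@H](C)C[C@]3(CO3)C[C@@H]2[C@@H](O)[C@@]1(C)O | intermediate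
23 | 7β-[(benzyloxy)methyl]-3β-[(2R)-butan-2-yl]-1α,2α,7α-trihydroxy-2β,4α,5β-trimethyldecahydronaphthalene-4β-carbonitrile | CC[C@@H](C)[C@@H]1[C@](C)(C#N)[C@@H]2[C@H](C)C[C@](O)(COCc3ccccc3)C[C@@H]2[C@@H](O)[C@@]1(C)O | intermediate
24 | 7β-[(benzyloxy)methyl]-3β-[(2R)-butan-2-yl]-1α,2α,7α-trihydroxy-2β,4α,5β-trimethyldecahydronaphthalene-4β-carbaldehyde | CC[C@@H](C)[C@@H]1[C@](C)(C=O)[C@@H]2[C@H](C)C[C@](O)(COCc3ccccc3)C[C@@H]2[C@@H](O)[C@@]1(C)O | intermediate
25 | 7β-[(benzyloxy)methyl]-3β-[(2R)-butan-2-yl]-4β-(1-hydroxyprop-2-en-1-yl)-2β,4α,5β-trimethyldecahydronaphthalene-1α,2α,7α-triol (carbinol epimers) | CC[C@@H](C)[C@@H]1[C@](C)(C(O)C=C)[C@@H]2[C@H](C)C[C@](O)(COCc3ccccc3)C[C@@H]2[C@@H](O)[C@@]1(C)O | intermediate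
26 | 7β-[(benzyloxy)methyl]-3β-[(2R)-butan-2-yl]-2α,7α-dihydroxy-2β,4α,5β-trimethyl-4β-(prop-2-enoyl)octahydronaphthalen-1(2H)-one | CC[C@@H](C)[C@@H]1[C@](C)(C(=O)C=C)[C@@H]2[C@H](C)C[C@](O)(COCc3ccccc3)C[C@@H]2C(=O)[C@@]1(C)O | intermediate
27 | 7β-[(benzyloxy)methyl]-3β-[(2R)-butan-2-yl]-2α,7α-dihydroxy-2β,4α,5β-trimethyl-4β-[3-(4,4,5,5-tetramethyl-1,3,2-dioxaborolan-2-yl)propanoyl]octahydronaphthalen-1(2H)-one | CC[C@@H](C)[C@@H]1[C@](C)(C(=O)CCB3OC(C)(C)C(C)(C)O3)[C@@H]2[C@H](C)C[C@](O)(COCc4ccccc4)C[C@@H]2C(=O)[C@@]1(C)O | intermediate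
28 | 7β-[(benzyloxy)methyl]-3β-[(2R)-butan-2-yl]-2α,7α-dihydroxy-4β-(3-hydroxypropanoyl)-2β,4α,5β-trimethyloctahydronaphthalen-1(2H)-one | CC[C@@H](C)[C@@H]1[C@](C)(C(=O)CCO)[C@@H]2[C@H](C)C[C@](O)(COCc3ccccc3)C[C@@H]2C(=O)[C@@]1(C)O | intermediate
29 | (2S,3R,4R,4aR,5R,7R,8aS)-3-[(2R)-butan-2-yl]-2,7-dihydroxy-7-(hydroxymethyl)-4-(3-hydroxypropanoyl)-2,4,5-trimethyloctahydronaphthalen-1(2H)-one | CC[C@@H](C)[C@@H]1[C@](C)(C(=O)CCO)[C@@H]2[C@H](C)C[C@](O)(CO)C[C@@H]2C(=O)[C@@]1(C)O | target

## Step count and least certain steps

Total step count: 24. Longest linear sequence: 24 steps (1 → 29); compounds 3 and 15 enter as purchased partners.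

**Step 12 (key step).** Three things may go wrong.
- Loss of diene-face selectivity, if ring A reacts through the half-chair with the sec-butyl group axial and the C1 silyl ether pseudo-equatorial, so that the α face opens.
- Slow bond formation at the neopentyl C4a, which would let the regioisomeric adduct, ene products or oligomers compete.
- Ionisation of the allylic silyl ether by the Lewis acid.

Fallback, from 14 and back at 16: the same two bonds are formed under reagent control. Diene 14 and 3-acryloyl-1,3-oxazolidin-2-one are combined with the divalent copper catalyst [Cu((R,R)-t-Bu-box)](SbF6)2 (10 mol %, CH2Cl2, −40 °C; ligand enantiomer chosen for β-face attack). Two-point binding raises the reactivity and the endo preference and lets the catalyst choose the diene face, and should give the N-acyloxazolidinone adduct F1. Methanolysis (MeOMgBr, MeOH/CH2Cl2, 0 °C) converts F1 into 16.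

**Step 2.** Most likely failures are protodeboronation of the α-branched alkenylboronic acid, slow insertion at the β carbon next to the quaternary centre, a second addition to the remaining enone, or erosion of the preference for attack syn to the nitrile. Fallback, from 2 and back at 4: but-2-yne is hydroaluminated with i-Bu2AlH (syn addition, hexane, 50 °C) to (E)-but-2-en-2-yl(diisobutyl)alane F2. F2 is added to 2 under Cu(OTf)2 (2 mol %) with a chiral phosphoramidite ligand in Et2O at −30 °C, and protonation of the aluminium enolate gives 4.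

**Step 4.** Most likely failures are mismatched double stereodifferentiation next to C3 and C4, deactivation of the cationic iridium catalyst by the nitrile, or alkene isomerisation before reduction; each would give a mixture at the sec-butyl centre. Fallback, from 2 and back at 6, uses substrate control by allylic 1,3-strain in place of catalyst control:
- (Z)-2-bromobut-2-ene is lithiated (t-BuLi, −78 °C) and trapped with 2-isopropoxy-4,4,5,5-tetramethyl-1,3,2-dioxaborolane to give 2-[(2E)-but-2-en-2-yl]-4,4,5,5-tetramethyl-1,3,2-dioxaborolane F3.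
- Rhodium-catalysed addition of F3 to 2 as in step 2 gives 6-[(2Z)-but-2-en-2-yl]-1-methyl-4-oxocyclohex-2-ene-1-carbonitrile F4 (ring cis to the terminal methyl).
- Methylation as in step 3 gives its 2α-methyl derivative F5.
- Hydrogenation over Pd/C (H2, EtOAc) reduces both double bonds to 6.

In F5 the C3–H bond has to eclipse the alkene to avoid A(1,3) strain with the cis methyl group. The quaternary C4 then covers one face and hydrogen adds from the C2 side, which on a model corresponds to the (R) centre.

**Step 14.** The Mitsunobu activation of the β-branched, crowded primary alcohol may be slow and may give elimination or recovered alcohol. Fallback, from 17 and back at 18: the alcohol is converted into the primary iodide F6 (I2, PPh3, imidazole, toluene), which is reduced in a radical chain (Bu3SnH, AIBN, benzene, 80 °C).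

**Step 17.** Possible failures are inhibition of the cationic catalyst by nitrile coordination or diol chelation, redox isomerisation of the allylic alcohol to the C1 ketone (which would lose control of C8a), or hydrogen delivery from the β face. Fallback, from 20 and back at 21: 1,4-reduction with [CuH(PPh3)]6 (hexameric monovalent copper hydride, benzene, rt). Hydride should add to C8a from the α face, away from the syn-axial C2 methyl and C4 nitrile, and the copper enolate is protonated at C8 on work-up; no new compound is formed.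

**Step 18.** Ring B may react through another conformer, so that equatorial methylene transfer gives the C7 epimer; enolisation of the ketone by the basic ylide may also slow the reaction. Fallback, from 21 and back at 23:
- Wittig methylenation (Ph3P=CH2, THF) gives 3β-[(2R)-butan-2-yl]-1α,2α-dihydroxy-2β,4α,5β-trimethyl-7-methylidenedecahydronaphthalene-4β-carbonitrile F7.
- Dihydroxylation (OsO4 cat., N-methylmorpholine N-oxide) brings the oxygen, not the carbon, in from the equatorial direction and so gives the complementary sense, the tetraol F8.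
- Benzylation of the primary hydroxyl through the stannylene acetal (Bu2SnO, then BnBr, CsF) gives 23.

## Further compounds

F1 | step 12 | 3-{[3β-[(2R)-butan-2-yl]-4β-cyano-2β,4α-dimethyl-1α,2α-bis(triethylsilyloxy)-1,2,3,4,4a,5,6,7-octahydronaphthalen-5β-yl]carbonyl}-1,3-oxazolidin-2-one | CC[C@@H](C)[C@@H]1[C@](C)(C#N)[C@@H]2[C@H](C(=O)N3CCOC3=O)CCC=C2[C@@H](O[Si](CC)(CC)CC)[C@@]1(C)O[Si](CC)(CC)CC
F2 | step 2 | (E)-but-2-en-2-yl(diisobutyl)alane | C/C=C(\C)[Al](CC(C)C)CC(C)C
F3 | step 4 | 2-[(2E)-but-2-en-2-yl]-4,4,5,5-tetramethyl-1,3,2-dioxaborolane | C/C=C(/C)B1OC(C)(C)C(C)(C)O1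
F4 | step 4 | 6-[(2Z)-but-2-en-2-yl]-1-methyl-4-oxocyclohex-2-ene-1-carbonitrile (3β-butenyl, 4α-methyl, 4β-nitrile) | C/C=C(C)\[C@@H]1[C@](C)(C#N)C=CC(=O)C1
F5 | step 4 | 6-[(2Z)-but-2-en-2-yl]-1,5-dimethyl-4-oxocyclohex-2-ene-1-carbonitrile (2α-methyl) | C/C=C(C)\[C@@H]1[C@](C)(C#N)C=CC(=O)[C@H]1C
F6 | step 14 | 3β-[(2R)-butan-2-yl]-5β-(iodomethyl)-2β,4α-dimethyl-1α,2α-bis(triethylsilyloxy)-1,2,3,4,4a,5,6,7-octahydronaphthalene-4β-carbonitrile | CC[C@@H](C)[C@@H]1[C@](C)(C#N)[C@@H]2[C@H](CI)CCC=C2[C@@H](O[Si](CC)(CC)CC)[C@@]1(C)O[Si](CC)(CC)CC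
F0 | step 17 | none | none
F7 | step 18 | 3β-[(2R)-butan-2-yl]-1α,2α-dihydroxy-2β,4α,5β-trimethyl-7-methylidenedecahydronaphthalene-4β-carbonitrile | CC[C@@H](C)[C@@H]1[C@](C)(C#N)[C@@H]2[C@H](C)CC(=C)C[C@@H]2[C@@H](O)[C@@]1(C)O
F8 | step 18 | 3β-[(2R)-butan-2-yl]-1α,2α,7α-trihydroxy-7β-(hydroxymethyl)-2β,4α,5β-trimethyldecahydronaphthalene-4β-carbonitrile | CC[C@@H](C)[C@@H]1[C@](C)(C#N)[C@@H]2[C@H](C)C[C@](O)(CO)C[C@@H]2[C@@H](O)[C@@]1(C)O
A1 | alternative 1 | tert-butyl 2-[5-ethyl-3-(4-methoxy-2-methylphenyl)-3-methyl-2-oxotetrahydropyran-4-yl]acetate (lactone with C3 and benzylic quaternary C4 set) | CC[C@H]1COC(=O)[C@](C)(c2ccc(OC)cc2C)[C@@H]1CC(=O)OC(C)(C)C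
A2 | alternative 1 | 5-ethyl-3-(4-methoxy-2-methylphenyl)-5,6-dihydro-2H-pyran-2-one | CC[C@H]1COC(=O)C(c2ccc(OC)cc2C)=C1
A3 | alternative 2 | tricyclic nitro adduct (bridgehead C7 silyl ether, C5=C6 alkene, C4′ epimers) | CC[C@@H](C)[C@@H]1[C@]2(C)C([N+](=O)[O-])[C@@]3(O[Si](C)(C)C(C)(C)C)C=C(C)[C@@H]2[C@H](C3)C(=O)[C@@]1(C)O[Si](C)(C)C
A4 | alternative 2 | ring B silyl dienol ether tethered through C8a–C1–C2–C3 to the (E)-nitroalkene | CC[C@@H](C)[C@@H]([C@](C)(O[Si](C)(C)C)C(=O)[C@H]1CC(O[Si](C)(C)C(C)(C)C)=CC(C)=C1)/C(C)=C/[N+](=O)[O-]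
A5 | alternative 3 | cis-decalin C4 carboxylic acid with C1=C2 alkene and C7 dioxolane | CC[C@@H](C)[C@@H]1[C@](C)(C(=O)O)[C@@H]2[C@H](C)CC3(OCCO3)C[C@@H]2C=C1C
A6 | alternative 3 | cis-fused δ-lactone (carbonyl C4′, ring oxygen on C1, (E)-alkenyl chain C2=C3 on C1, C7 dioxolane) | CC[C@@H](C)/C=C(C)/[C@H]1OC(=O)C(C)[C@@H]2[C@H](C)CC3(OCCO3)C[C@@H]21
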